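**Retrosynthetic overview**
1. Last step: a double Cope rearrangement of a bis-germacranolide forms both cyclohexane rings at once (C5–C10 and C5'–C10'). Each half is controlled by its own lactone stereocentres, which explains the opposite C5/C10 sense in the two halves.
2. The bis-germacranolide comes from two molecules of one monomer, the cis-fused (7R,8R)-germacra-1(10),4,11(13)-trien-12,8-olide. The C13–C13' bond is made by reductive tail-to-tail coupling, and one selenoxide elimination then gives the net "ene dimer".
3. The monomer comes from an acyclic bromo aldehyde. Forming the C7–C8 bond closes the ten-membered ring, and the 8-alkoxide closes the γ-lactone on the C12 ester in the same flask.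
4. The bromo aldehyde comes from geranyl bromide, vinyl Grignard reagent, CO and methyl 2-(bromomethyl)acrylate.
5. Ring order: ten-membered carbocycle, then γ-lactone (before dimerisation), then the two cyclohexanes (last).

Assumption: germacrane numbering (C1–C15, primes for the half that ends as the saturated lactone) is used for all macrocycles and for the target. The (S,S)-ligand of step 6 is taken to give the 8R series; its mirror image is used if the sense is opposite.

**Step 1**
Reactants: 1 geranyl bromide [(2E)-1-bromo-3,7-dimethylocta-2,6-diene]; 2 vinylmagnesium bromide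
Product: 3 (4E)-5,9-dimethyldeca-1,4,8-triene
Conditions: CuI (10 mol%), THF, −30 to 0 °C
Reagents that add atoms: none
Why: Copper-catalysed Grignard cross-coupling (Kochi type) displaces the primary allylic bromide in SN2 fashion at the less hindered terminus, keeps the E alkene and installs the terminal vinyl group (future C7) that step 5 needs; no stereocentre is formed.

**Step 2**
Reactants: 3 (4E)-5,9-dimethyldeca-1,4,8-triene
Product: 4 (2E,6E)-2,6-dimethyldeca-2,6,9-trien-1-ol
Conditions: SeO2 (0.3 equiv), t-BuOOH (3 equiv), salicylic acid (0.1 equiv), CH2Cl2, 0 to 23 °C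
Reagents that add atoms: tert-butyl hydroperoxide CC(C)(C)OO
Why: Catalytic SeO2 allylic oxidation (ene reaction followed by [2,3]-sigmatropic shift, Sharpless conditions) attacks the most accessible and most electron-rich alkene, the terminal isopropylidene, and oxidises only its E methyl group, which fixes the E geometry of the future C1=C10 bond and leaves the vinyl group alone; no stereocentre is formed.

**Step 3**
Reactants: 4 (2E,6E)-2,6-dimethyldeca-2,6,9-trien-1-ol
Product: 5 (2E,6E)-1-bromo-2,6-dimethyldeca-2,6,9-triene
Conditions: CBr4 (1.2 equiv), PPh3 (1.25 equiv), CH2Cl2, −20 °C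
Reagents that add atoms: carbon tetrabromide BrC(Br)(Br)Br
Why: Appel reaction: neutral activation of the primary allylic alcohol by PPh3/CBr4 and SN2 displacement by bromide keep both E alkenes and the skipped diene in place; no stereocentre is formed.

**Step 4**
Reactants: 5 (2E,6E)-1-bromo-2,6-dimethyldeca-2,6,9-triene
Product: 6 (3E,7E)-3,7-dimethylundeca-3,7,10-trienal
Conditions: Pd(PPh3)4 (4 mol%), CO (3 bar), Bu3SnH (1.1 equiv, syringe pump, 3 h), THF, 50 °C
Reagents that add atoms: carbon monoxide [C-]#[O+]
Why: Palladium-catalysed carbonylative reduction of an allylic halide (Stille formylation: oxidative addition, CO insertion at the less substituted allyl terminus, hydride transfer from tin) adds C8 as a β,γ-unsaturated aldehyde with retention of the E alkene under neutral conditions that do not move the double bond into conjugation; no stereocentre is formed.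

**Step 5**
Reactants: 6 (3E,7E)-3,7-dimethylundeca-3,7,10-trienal; 7 methyl 2-(bromomethyl)acrylate (5 equiv)
Product: 8 methyl (2Z,5E,9E)-2-(bromomethyl)-6,10-dimethyl-12-oxododeca-2,5,9-trienoate
Conditions: second-generation Hoveyda–Grubbs catalyst (5 mol%), 1,4-benzoquinone (10 mol%), CH2Cl2, 40 °C
Reagents that add atoms: none
Why: Olefin cross-metathesis of the only monosubstituted alkene of 6 with an excess of the 1,1-disubstituted acrylate 7 gives the thermodynamically preferred trisubstituted enoate (C6 trans to the ester, cis to CH2Br), the trisubstituted alkenes being inert and ring closure onto them being impossible for an E alkene in a small ring, while benzoquinone suppresses ruthenium hydride isomerisation; no stereocentre is formed.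

**Step 6**
Reactants: 8 methyl (2Z,5E,9E)-2-(bromomethyl)-6,10-dimethyl-12-oxododeca-2,5,9-trienoate
Product: 11 (1(10)E,4E,7R,8R)-germacra-1(10),4,11(13)-trien-12,8-olide (cis-fused; H-7 α; H-8 α), via allylchromium dichloride 9 (not isolated), via chromium alkoxide of the hydroxy ester 10 (not isolated)
Conditions: CrCl2 (4 equiv), (S,S)-3,6-di-tert-butyl-1,8-bis(4-isopropyl-4,5-dihydrooxazol-2-yl)-9H-carbazole (4.4 equiv), i-Pr2NEt (4.4 equiv), THF, 23 °C; 8 added by syringe pump over 12 h (final 2 mM); aqueous work-up
Reagents that add atoms: none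
Why: Proposed new method: an enantioselective, macrocyclising Nozaki–Hiyama–Kishi 2-(alkoxycarbonyl)allylation in which divalent chromium turns the allylic bromide into the ligand-bound allylchromium 9 that keeps C6 cis to the CH2Cr group, attacks the aldehyde through C7 in a chair transition state that gives the syn (7R,8R) adduct 10 with the ligand choosing the aldehyde face, and the 8-alkoxide then closes the γ-lactone on the C12 ester just as an 8-hydroxy acid does in the presumed biogenesis; the closest known reactions are the intermolecular chromium/carbazole-bis(oxazoline) allylation–lactonisation of aldehydes with 2-(bromomethyl)acrylates (cis-β,γ-disubstituted lactones, high ee) and the racemic chromium-mediated closure of ten-membered germacranolide rings.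

**Step 7**
Reactants: 11 (1(10)E,4E,7R,8R)-germacra-1(10),4,11(13)-trien-12,8-olide (two molecules)
Product: 13 C2-symmetric hydrodimer 13,13'-bi[(1(10)E,4E,7R,8R,11S)-germacra-1(10),4-dien-12,8-olide], via bis(samarium enolate) 12 (not isolated)
Conditions: SmI2 (1.1 equiv per lactone, 0.1 M in THF), HMPA (4 equiv), t-BuOH (1.0 equiv per lactone), 0.3 M in 11, 0 °C, 5 min
Reagents that add atoms: none
Why: Samarium diiodide hydrodimerisation of a conjugated ester (reductive β,β-coupling): the radical anions of two lactones join at their unhindered methylene carbons to give the bis-enolate 12, t-BuOH protonates each enolate from the convex α face of the cis-fused bicycle (the face of H-7 and H-8) and so sets 11S and 11'S, isolated alkenes are not reduced and 0 °C is far below the temperature of the Cope rearrangement.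

**Step 8**
Reactants: 13 C2-symmetric hydrodimer
Product: 17 bis-germacranolide 7(11)-ene (butenolide half 8R; saturated half 7'R,8'R,11'S), via lithium enolate 14 (not isolated), via selenide 15 (not isolated), via selenoxide 16 (not isolated)
Conditions: LiN(i-Pr)2 (1.0 equiv), THF, −78 °C; PhSeBr (1.0 equiv), −78 °C; then mCPBA (1.0 equiv) in CH2Cl2, −78 °C; i-Pr2NEt, −78 to 25 °C
Reagents that add atoms: none
Why: Selenoxide syn-elimination (Reich–Grieco lactone desaturation): one equivalent of base makes the mono-enolate 14, PhSeBr enters from the convex α face to give 15 with selenium cis to H-7, and the selenoxide 16 therefore eliminates towards C7 to give the tetrasubstituted endocyclic C7=C11 butenolide (the normal outcome for cis-fused lactones that have a syn ring-fusion hydrogen) at or below 25 °C, which removes the C7 and C11 stereocentres of that half, leaves 8R untouched and stays below the Cope threshold, while selenium is oxidised much faster than the ring alkenes at −78 °C and unreacted 13 is recycled.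

**Step 9**
Reactants: 17 bis-germacranolide 7(11)-ene
Product: 19 CNP0332736.1, via half-rearranged dimer 18 (not isolated)
Conditions: toluene (5 mM), BHT (5 mol%), sealed tube, 150 °C, 8 h
Reagents that add atoms: none
Why: Two thermal Cope rearrangements through chair transition states of the E,E-cyclodeca-1,5-dienes make both cyclohexane rings (C5–C10 and C5'–C10') as in the presumed biogenesis of elemanolides; in the butenolide half the flat lactone keeps the C8–O bond pseudo-equatorial so that 8R enforces 5R,10R, in the saturated half only the chair with the C7'–C11' bond equatorial avoids pushing the C13' chain on C11' over the forming ring so that 7'R and 11'S enforce 5'S,10'S, and the E,E geometry fixes the trans vinyl/isopropenyl relation in each ring.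

**Compound list**
1 | geranyl bromide, (2E)-1-bromo-3,7-dimethylocta-2,6-diene | CC(C)=CCC/C(C)=C/CBr | starting material
2 | vinylmagnesium bromide | C=C[Mg]Br | starting material
3 | (4E)-5,9-dimethyldeca-1,4,8-triene | CC(C)=CCC/C(C)=C/CC=C | intermediate
4 | (2E,6E)-2,6-dimethyldeca-2,6,9-trien-1-ol | OC/C(C)=C/CC/C(C)=C/CC=C | intermediate
5 | (2E,6E)-1-bromo-2,6-dimethyldeca-2,6,9-triene | BrC/C(C)=C/CC/C(C)=C/CC=C | intermediate
6 | (3E,7E)-3,7-dimethylundeca-3,7,10-trienal | O=CC/C(C)=C/CC/C(C)=C/CC=C | intermediate
7 | methyl 2-(bromomethyl)acrylate | C=C(CBr)C(=O)OC | starting material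
8 | methyl (2Z,5E,9E)-2-(bromomethyl)-6,10-dimethyl-12-oxododeca-2,5,9-trienoate | O=CC/C(C)=C/CC/C(C)=C/C/C=C(\CBr)C(=O)OC | intermediate
9 | allylchromium dichloride from 8 (ligand omitted) | O=CC/C(C)=C/CC/C(C)=C/C/C=C(\C[Cr](Cl)Cl)C(=O)OC | intermediate
10 | chromium alkoxide of methyl (1(10)E,4E,7R,8R)-8-hydroxygermacra-1(10),4,11(13)-trien-12-oate | Cl[Cr](Cl)O[C@@H]1C/C(C)=C/CC/C(C)=C/C[C@@H]1C(=C)C(=O)OC | intermediate
11 | (1(10)E,4E,7R,8R)-germacra-1(10),4,11(13)-trien-12,8-olide, cis-fused | C=C1C(=O)O[C@@H]2C/C(C)=C/CC/C(C)=C/C[C@H]12 | intermediate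
12 | bis(diiodosamarium enolate) of the C13–C13' dimer | C(CC1=C(O[Sm](I)I)O[C@@H]2C/C(C)=C/CC/C(C)=C/C[C@H]12)C3=C(O[Sm](I)I)O[C@@H]4C/C(C)=C/CC/C(C)=C/C[C@H]34 | intermediate
13 | 13,13'-bi[(1(10)E,4E,7R,8R,11S)-germacra-1(10),4-dien-12,8-olide], C2-symmetric | C(C[C@@H]1C(=O)O[C@@H]2C/C(C)=C/CC/C(C)=C/C[C@H]12)[C@@H]3C(=O)O[C@@H]4C/C(C)=C/CC/C(C)=C/C[C@H]34 | intermediate
14 | mono lithium enolate of 13 | C(CC1=C([O-])O[C@@H]2C/C(C)=C/CC/C(C)=C/C[C@H]12)[C@@H]3C(=O)O[C@@H]4C/C(C)=C/CC/C(C)=C/C[C@H]34.[Li+] | intermediate
15 | 11α-phenylselanyl derivative of 13 (Se cis to H-7) | C(C[C@]1([Se]c5ccccc5)C(=O)O[C@@H]2C/C(C)=C/CC/C(C)=C/C[C@H]12)[C@@H]3C(=O)O[C@@H]4C/C(C)=C/CC/C(C)=C/C[C@H]34 | intermediate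
16 | selenoxide of 15 | C(C[C@]1([Se](=O)c5ccccc5)C(=O)O[C@@H]2C/C(C)=C/CC/C(C)=C/C[C@H]12)[C@@H]3C(=O)O[C@@H]4C/C(C)=C/CC/C(C)=C/C[C@H]34 | intermediate
17 | (1(10)E,4E,8R)-germacra-1(10),4,7(11)-trien-12,8-olide joined C13–C13' to (1'(10')E,4'E,7'R,8'R,11'S)-germacra-1'(10'),4'-dien-12',8'-olide | O=C1O[C@@H]2C/C(C)=C/CC/C(C)=C/CC2=C1CC[C@@H]3C(=O)O[C@@H]4C/C(C)=C/CC/C(C)=C/C[C@H]34 | intermediate
18 | (5R,8R,10R)-elema-1,3,7(11)-trien-12,8-olide half joined C13–C13' to the unchanged (7'R,8'R,11'S)-germacradienolide half | C=C[C@@]1(C)C[C@H]2OC(=O)C(CC[C@@H]3C(=O)O[C@@H]4C/C(C)=C/CC/C(C)=C/C[C@H]34)=C2C[C@@H]1C(=C)C | intermediate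
19 | CNP0332736.1: (5R,8R,10R)-elema-1,3,7(11)-trien-12,8-olide joined C13–C13' to (5'S,7'R,8'R,10'S,11'S)-elema-1',3'-dien-12',8'-olide | C=C[C@@]1(C)C[C@H]2OC(=O)C(CC[C@@H]3C(=O)O[C@@H]4C[C@@](C)(C=C)[C@H](C(=C)C)C[C@H]34)=C2C[C@@H]1C(=C)C | target

**Total step count:** 9. **Longest linear sequence:** 9 (from geranyl bromide; both halves come from the same monomer).

**Three steps most likely to fail**

Step 6 (ring closure). The risks are oligomers, the trans-lactone, or low ee from a ligand that has never been tested in a macrocyclisation.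
- The fallback sets out from 8 and comes back at 11.
- The bromide is exchanged for boron with B2pin2 under Pd2(dba)3 catalysis. No base is used, so the aldehyde survives. This gives methyl (2E,5E,9E)-6,10-dimethyl-12-oxo-2-[(pinacolboryl)methyl]dodeca-2,5,9-trienoate F1, an ester-deactivated allylboronate that is inert at 23 °C.
- Under high dilution, the BINOL-derived phosphoric acid TRIP, in the enantiomer that leads to the 8R series, triggers an intramolecular allylboration through a closed six-membered chair.
- In that chair the fixed alkene geometry (C6 cis to CH2B) can only give the syn adduct, the pinacol borate of the hydroxy ester F2, which lactonises in the flask to 11.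

Step 7 (dimerisation). The risks are plain 1,4-reduction to the 11,13-dihydro monomer, or anionic oligomerisation.
- The fallback sets out from 11 and comes back at 13, and makes the same bond with a two-component radical reaction.
- Benzeneselenol (cat. Et3N, 0 °C) adds to one portion of 11 to give the (11S)-13-phenylselanyl-11,13-dihydro lactone F3.
- (Me3Si)3SiH with Et3B/air at 0 to 23 °C turns it into the primary, nucleophilic C13 radical.
- This radical adds to the methylene carbon of a second portion of 11 (3 equiv, Giese addition).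
- The α-carbonyl radical then takes hydrogen from the silane on the convex face and gives 13.

Step 9 (double Cope). The risks are an incomplete equilibrium or imperfect facial control in the saturated half.
- The fallback sets out from 11 and comes back at 19, and separates the two rearrangements.
- The monomer 11 is heated alone (toluene, 150 °C) to (5S,7R,8R,10S)-elema-1,3,11(13)-trien-12,8-olide F4. Any 5,10-diastereomer is removed at this small-molecule stage.
- The C13 radical from F3 (conditions as above) is added to F4 (3 equiv) to give the mixed hydrodimer F5.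
- Treatment as in step 8 goes through the lithium enolate F6, the selenide F7 and the selenoxide F8. The regioisomer functionalised in the elemanolide half is separated off.
- The product is the germacranolide-butenolide/elemanolide dimer F9. Its single remaining Cope rearrangement, the one with the stronger facial bias, gives 19.

**Further compounds**
F1 | step 6 | methyl (2E,5E,9E)-6,10-dimethyl-12-oxo-2-[(4,4,5,5-tetramethyl-1,3,2-dioxaborolan-2-yl)methyl]dodeca-2,5,9-trienoate | O=CC/C(C)=C/CC/C(C)=C/C/C=C(\CB1OC(C)(C)C(C)(C)O1)C(=O)OC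
F2 | step 6 | pinacol borate of methyl (1(10)E,4E,7R,8R)-8-hydroxygermacra-1(10),4,11(13)-trien-12-oate | CC1(C)OB(O[C@@H]2C/C(C)=C/CC/C(C)=C/C[C@@H]2C(=C)C(=O)OC)OC1(C)C
F3 | step 7 | (1(10)E,4E,7R,8R,11S)-13-(phenylselanyl)germacra-1(10),4-dien-12,8-olide | c3ccc(cc3)[Se]C[C@@H]1C(=O)O[C@@H]2C/C(C)=C/CC/C(C)=C/C[C@H]12
F4 | step 9 | (5S,7R,8R,10S)-elema-1,3,11(13)-trien-12,8-olide | C=C1C(=O)O[C@@H]2C[C@@](C)(C=C)[C@H](C(=C)C)C[C@H]12
F5 | step 9 | mixed hydrodimer, (7R,8R,11S)-germacradienolide half joined C13–C13' to (5'S,7'R,8'R,10'S,11'S)-elemadienolide half | C(C[C@@H]1C(=O)O[C@@H]2C/C(C)=C/CC/C(C)=C/C[C@H]12)[C@@H]3C(=O)O[C@@H]4C[C@@](C)(C=C)[C@H](C(=C)C)C[C@H]34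
F6 | step 9 | lithium enolate of F5 (germacranolide half) | C(CC1=C([O-])O[C@@H]2C/C(C)=C/CC/C(C)=C/C[C@H]12)[C@@H]3C(=O)O[C@@H]4C[C@@](C)(C=C)[C@H](C(=C)C)C[C@H]34.[Li+]
F7 | step 9 | 11α-phenylselanyl derivative of F5 | C(C[C@]1([Se]c5ccccc5)C(=O)O[C@@H]2C/C(C)=C/CC/C(C)=C/C[C@H]12)[C@@H]3C(=O)O[C@@H]4C[C@@](C)(C=C)[C@H](C(=C)C)C[C@H]34
F8 | step 9 | selenoxide of F7 | C(C[C@]1([Se](=O)c5ccccc5)C(=O)O[C@@H]2C/C(C)=C/CC/C(C)=C/C[C@H]12)[C@@H]3C(=O)O[C@@H]4C[C@@](C)(C=C)[C@H](C(=C)C)C[C@H]34
F9 | step 9 | (8R)-germacra-1(10),4,7(11)-trien-12,8-olide half joined C13–C13' to (5'S,7'R,8'R,10'S,11'S)-elemadienolide half | O=C1O[C@@H]2C/C(C)=C/CC/C(C)=C/CC2=C1CC[C@@H]3C(=O)O[C@@H]4C[C@@](C)(C=C)[C@H](C(=C)C)C[C@H]34
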